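**Retrosynthetic overview**

1. Numbering used below (daucane): C1 = quaternary ring-fusion carbon with the methyl, C2/C3 = CH2 groups of the five-membered ring, C4 = carbinol carbon with the isopropyl group, C5 = ring-fusion CH, C6 = CH–OBz, C7 = CH2, C8/C9 = oxirane carbons (C8 carries the methyl), C10 = CH2.
2. End game: benzoate from the C6 hydroxyl; oxirane from the C8=C9 alkene by hydroxyl-directed epoxidation; seven-membered ring by ring-closing metathesis (C8=C9) between an allyl group on C1 and a methallyl carbinol chain on C5; isopropyl group by addition to a C4 cyclopentanone.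
3. Key disconnection: the 2,3,3-trisubstituted cyclopentanone is opened at C1–C5 and C3–C4 to an acyclic allyl vinyl ether (tandem Claisen rearrangement / rhodium hydroacylation). The enabling feature is that, in the five-membered ring, the oxygen-bearing C4 is flanked by C5–H, then by the quaternary C1, then by the unsubstituted C2–C3 pair; O–C4–C5–C1–C2–C3 is therefore the retron of a 4-pentenal and of an O–C4=C5 / C1=C2–C3–O allyl vinyl ether, whose ether oxygen ends up as the C4 hydroxyl.
4. The ether comes from an (E)-vinyl iodide (C6 stereocentre set by an asymmetric glyoxylate-ene reaction) and (2E)-3-methylhexa-2,5-dien-1-ol by copper-catalysed C–O coupling.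
5. Order of ring formation: five-membered ring (step 7), seven-membered ring (step 9), oxirane (step 11).

Key step: step 7

**Route**

Step 1
Reactants: 1 ethyl glyoxylate; 2 isobutene (2-methylprop-1-ene)
Product: 3 ethyl (2S)-2-hydroxy-4-methylpent-4-enoate
Conditions: (S)-1,1'-bi-2-naphthol (10 mol %), TiCl2(OiPr)2 (10 mol %), 4 Å MS, CH2Cl2, −30 °C
Reagents that add atoms: none
Why: Catalytic asymmetric carbonyl-ene (glyoxylate-ene) reaction, in which the binaphthol–titanium Lewis acid shields one face of the bound glyoxylate so that isobutene should add to give the (S)-carbinol (future C6), the (S)-ligand being chosen from the known sense of induction of this catalyst class.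

Step 2
Reactants: 3 ethyl (2S)-2-hydroxy-4-methylpent-4-enoate
Product: 4 ethyl (2S)-2-{[tert-butyl(dimethyl)silyl]oxy}-4-methylpent-4-enoate
Conditions: TBSCl, imidazole, DMF, rt
Reagents that add atoms: tert-butyldimethylsilyl chloride, CC(C)(C)[Si](C)(C)Cl
Why: Standard silyl ether formation on a secondary alcohol, which does not touch the stereocentre.

Step 3
Reactants: 4 ethyl (2S)-2-{[tert-butyl(dimethyl)silyl]oxy}-4-methylpent-4-enoate
Product: 5 (2S)-2-{[tert-butyl(dimethyl)silyl]oxy}-4-methylpent-4-enal
Conditions: DIBAL-H (1.1 equiv), CH2Cl2, −78 °C; aq. potassium sodium tartrate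
Reagents that add atoms: none
Why: Partial reduction of an ester to the aldehyde by DIBAL-H, which stops at the aluminium hemiacetal at −78 °C (stabilised by the alpha-silyloxy group) and is non-basic, so the alpha-stereocentre should be kept.

Step 4
Reactants: 5 (2S)-2-{[tert-butyl(dimethyl)silyl]oxy}-4-methylpent-4-enal
Product: 6 tert-butyl{[(1E,3S)-1-iodo-5-methylhexa-1,5-dien-3-yl]oxy}dimethylsilane
Conditions: CrCl2 (6 equiv), CHI3 (2 equiv), THF/1,4-dioxane, 0 °C to rt
Reagents that add atoms: iodoform, IC(I)I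
Why: Takai olefination (geminal dichromium reagent from iodoform and CrCl2) should give the (E)-iodoalkene under non-basic conditions that spare the alpha-stereocentre.

Step 5
Reactants: 7 pent-1-en-4-yne
Product: 8 (2E)-3-methylhexa-2,5-dien-1-ol
Conditions: Me3Al (2 equiv), Cp2ZrCl2 (0.2 equiv), CH2Cl2, 0 °C to rt; n-BuLi, THF, −78 °C; (CH2O)n, to rt
Reagents that add atoms: trimethylaluminium, C[Al](C)C; paraformaldehyde (as formaldehyde), C=O
Why: Negishi zirconium-catalysed methylalumination adds methyl and aluminium syn across the terminal alkyne (methyl to the internal carbon), and hydroxymethylation of the alkenyl alanate with retention fixes the E trisubstituted alkene, the isolated terminal alkene being inert.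

Step 6
Reactants: 6 tert-butyl{[(1E,3S)-1-iodo-5-methylhexa-1,5-dien-3-yl]oxy}dimethylsilane; 8 (2E)-3-methylhexa-2,5-dien-1-ol
Product: 9 tert-butyl(dimethyl){[(1E,3S)-5-methyl-1-{[(2E)-3-methylhexa-2,5-dien-1-yl]oxy}hexa-1,5-dien-3-yl]oxy}silane
Conditions: CuI (10 mol %), 3,4,7,8-tetramethyl-1,10-phenanthroline (20 mol %), Cs2CO3 (1.5 equiv), toluene, 80 °C
Reagents that add atoms: none
Why: Copper-catalysed Ullmann-type C–O coupling of a vinyl iodide with an allylic alcohol proceeds with retention of the iodoalkene geometry, and at 80 °C the allyl vinyl ether should not yet rearrange.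

Step 7
Reactants: 9 tert-butyl(dimethyl){[(1E,3S)-5-methyl-1-{[(2E)-3-methylhexa-2,5-dien-1-yl]oxy}hexa-1,5-dien-3-yl]oxy}silane
Product: 11 (2S,3R)-2-[(1S)-1-{[tert-butyl(dimethyl)silyl]oxy}-3-methylbut-3-en-1-yl]-3-methyl-3-(prop-2-en-1-yl)cyclopentan-1-one, via 4-pentenal 10 (not isolated)
Conditions: [RhCl(cod)]2 (2.5 mol %), dppe (5 mol %), PhCN, 140 °C, sealed tube
Reagents that add atoms: none
Why: Heating triggers a [3,3]-sigmatropic (Claisen) rearrangement of the allyl vinyl ether through a chair transition state, which forms the C1–C5 bond and releases 4-pentenal 10; its formyl C–H then adds oxidatively to monovalent rhodium, the vinyl group on C1 inserts into Rh–H with rhodium at the terminal carbon, and C–C reductive elimination forms the C3–C4 bond (intramolecular alkene hydroacylation). The closest known reaction type is the rhodium-catalysed tandem Claisen rearrangement–hydroacylation of allyl vinyl ethers to cyclopentanones, which also covers substrates that build a quaternary carbon beside the new ketone ring. The five-membered ring (C4, C5, C1, C2, C3) is the only ring closed and it closes by reductive elimination from a six-membered acyl(alkyl)rhodium metallacycle, while the seven-membered ring is left to step 9. C1 and C5 are set together by the chair transition state: with both alkenes E, the C6 side chain on C5 and the allyl group on C1 are both equatorial and end up trans on the ring, with the side chain cis to the C1 methyl. The absolute sense is relayed from the C6 stereocentre, since the allyl terminus should attack C5 with C7 antiperiplanar to the forming bond and the silyloxy group in the inside position (the usual anti sense for electrophilic attack on (E)-allylic ethers), and no stereocentre is created in the ring closure. The step needs face selectivity in the Claisen event, which this allylic ether bias supplies, and chemoselective hydroacylation, which is secured because only the vinyl group stands in the 4-pentenal relationship to the formyl group while the allyl and methallyl alkenes could only give slower six-membered closures.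

Step 8
Reactants: 11 (2S,3R)-2-[(1S)-1-{[tert-butyl(dimethyl)silyl]oxy}-3-methylbut-3-en-1-yl]-3-methyl-3-(prop-2-en-1-yl)cyclopentan-1-one
Product: 12 (1R,2S,3R)-2-[(1S)-1-{[tert-butyl(dimethyl)silyl]oxy}-3-methylbut-3-en-1-yl]-3-methyl-1-(propan-2-yl)-3-(prop-2-en-1-yl)cyclopentan-1-ol
Conditions: iPrMgCl, anhydrous CeCl3, THF, −78 to 0 °C
Reagents that add atoms: isopropylmagnesium chloride, CC(C)[Mg]Cl
Why: Organocerium 1,2-addition suppresses enolisation and beta-hydride reduction of the hindered ketone, and the reagent should attack C4 from the face anti to the adjacent C5 side chain, which places the new hydroxyl cis to that chain and to the C1 methyl.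

Step 9
Reactants: 12 (1R,2S,3R)-2-[(1S)-1-{[tert-butyl(dimethyl)silyl]oxy}-3-methylbut-3-en-1-yl]-3-methyl-1-(propan-2-yl)-3-(prop-2-en-1-yl)cyclopentan-1-ol
Product: 13 (3R,3aS,4S,8aR)-4-{[tert-butyl(dimethyl)silyl]oxy}-6,8a-dimethyl-3-(propan-2-yl)-1,2,3,3a,4,5,8,8a-octahydroazulen-3-ol
Conditions: second-generation Grubbs catalyst RuCl2(=CHPh)(H2IMes)(PCy3) (5 mol %), CH2Cl2, 40 °C
Reagents that add atoms: none
Why: Ring-closing metathesis between the allyl alkene and the 1,1-disubstituted methallyl alkene closes the seven-membered ring as the trisubstituted C8=C9 alkene with loss of ethylene, the trans ring fusion being already fixed at C1 and C5.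

Step 10
Reactants: 13 (3R,3aS,4S,8aR)-4-{[tert-butyl(dimethyl)silyl]oxy}-6,8a-dimethyl-3-(propan-2-yl)-1,2,3,3a,4,5,8,8a-octahydroazulen-3-ol
Product: 14 (3R,3aS,4S,8aR)-6,8a-dimethyl-3-(propan-2-yl)-1,2,3,3a,4,5,8,8a-octahydroazulene-3,4-diol
Conditions: TBAF, THF, rt to 40 °C
Reagents that add atoms: none
Why: Fluoride-mediated desilylation of the secondary silyl ether, to which the tertiary alcohol and the alkene are inert.

Step 11
Reactants: 14 (3R,3aS,4S,8aR)-6,8a-dimethyl-3-(propan-2-yl)-1,2,3,3a,4,5,8,8a-octahydroazulene-3,4-diol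
Product: 15 epoxy diol: diol 14 with the C8=C9 alkene converted into an oxirane on the face of the C6 hydroxyl, anti to the C1 methyl
Conditions: VO(acac)2 (5 mol %), t-BuOOH (1.5 equiv), CH2Cl2, 0 °C to rt
Reagents that add atoms: tert-butyl hydroperoxide, CC(C)(C)OO
Why: Vanadium-catalysed hydroxyl-directed epoxidation, in which the homoallylic C6 hydroxyl binds the metal peroxide and should deliver oxygen to its own face of the C8=C9 alkene, which is also the face anti to the angular methyl.

Step 12
Reactants: 15 epoxy diol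
Product: 16 target CNP0340059.1 (6-benzoate of epoxy diol 15)
Conditions: Bz2O, Et3N, DMAP (cat.), CH2Cl2, rt
Reagents that add atoms: benzoic anhydride, O=C(OC(=O)c1ccccc1)c1ccccc1
Why: DMAP-catalysed acylation esterifies the secondary C6 hydroxyl selectively over the much less reactive tertiary C4 hydroxyl, and the chloride-free conditions spare the oxirane.

**Compound list**

1 | ethyl glyoxylate | CCOC(=O)C=O | starting material
2 | isobutene (2-methylprop-1-ene) | CC(C)=C | starting material
3 | ethyl (2S)-2-hydroxy-4-methylpent-4-enoate | CCOC(=O)[C@@H](O)CC(C)=C | intermediate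
4 | ethyl (2S)-2-{[tert-butyl(dimethyl)silyl]oxy}-4-methylpent-4-enoate | CCOC(=O)[C@@H](O[Si](C)(C)C(C)(C)C)CC(C)=C | intermediate
5 | (2S)-2-{[tert-butyl(dimethyl)silyl]oxy}-4-methylpent-4-enal | O=C[C@@H](O[Si](C)(C)C(C)(C)C)CC(C)=C | intermediate
6 | tert-butyl{[(1E,3S)-1-iodo-5-methylhexa-1,5-dien-3-yl]oxy}dimethylsilane | I/C=C/[C@@H](O[Si](C)(C)C(C)(C)C)CC(C)=C | intermediate
7 | pent-1-en-4-yne | C=CCC#C | starting material
8 | (2E)-3-methylhexa-2,5-dien-1-ol | C=CC/C(C)=C/CO | intermediate
9 | tert-butyl(dimethyl){[(1E,3S)-5-methyl-1-{[(2E)-3-methylhexa-2,5-dien-1-yl]oxy}hexa-1,5-dien-3-yl]oxy}silane | C=CC/C(C)=C/CO/C=C/[C@@H](O[Si](C)(C)C(C)(C)C)CC(C)=C | intermediate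
10 | (2S,3S)-2-[(1S)-1-{[tert-butyl(dimethyl)silyl]oxy}-3-methylbut-3-en-1-yl]-3-ethenyl-3-methylhex-5-enal (formed in the flask in step 7) | O=C[C@@H]([C@@](C)(CC=C)C=C)[C@@H](O[Si](C)(C)C(C)(C)C)CC(C)=C | intermediate
11 | (2S,3R)-2-[(1S)-1-{[tert-butyl(dimethyl)silyl]oxy}-3-methylbut-3-en-1-yl]-3-methyl-3-(prop-2-en-1-yl)cyclopentan-1-one | O=C1CC[C@](C)(CC=C)[C@H]1[C@@H](O[Si](C)(C)C(C)(C)C)CC(C)=C | intermediate
12 | (1R,2S,3R)-2-[(1S)-1-{[tert-butyl(dimethyl)silyl]oxy}-3-methylbut-3-en-1-yl]-3-methyl-1-(propan-2-yl)-3-(prop-2-en-1-yl)cyclopentan-1-ol | CC(C)[C@]1(O)CC[C@](C)(CC=C)[C@H]1[C@@H](O[Si](C)(C)C(C)(C)C)CC(C)=C | intermediate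
13 | (3R,3aS,4S,8aR)-4-{[tert-butyl(dimethyl)silyl]oxy}-6,8a-dimethyl-3-(propan-2-yl)-1,2,3,3a,4,5,8,8a-octahydroazulen-3-ol | CC(C)[C@]1(O)CC[C@]2(C)CC=C(C)C[C@H](O[Si](C)(C)C(C)(C)C)[C@H]21 | intermediate
14 | (3R,3aS,4S,8aR)-6,8a-dimethyl-3-(propan-2-yl)-1,2,3,3a,4,5,8,8a-octahydroazulene-3,4-diol | CC(C)[C@]1(O)CC[C@]2(C)CC=C(C)C[C@H](O)[C@H]21 | intermediate
15 | epoxy diol (oxirane at C8–C9 on the face of the C6 hydroxyl) | CC(C)[C@]1(O)CC[C@]2(C)C[C@@H]3O[C@]3(C)C[C@H](O)[C@H]21 | intermediate
16 | CNP0340059.1 (6-benzoate of 15) | CC(C)[C@]1(O)CC[C@]2(C)C[C@@H]3O[C@]3(C)C[C@H](OC(=O)c3ccccc3)[C@H]21 | target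

**Step count and risks**

Total step count: 12. Longest linear sequence: 11 steps (steps 1–4 and 6–12).

Steps most likely to fail:

Step 7. The C6 stereocentre may discriminate the two faces of the enol ether only weakly in the Claisen event. In addition, rhodium hydride species at 140 °C may shift the allyl double bond or decarbonylate 10 before the ring closes. The fallback sets out from 8 and comes back at 10, which is then isolated and closed to 11. It separates the two bond formations and runs the sigmatropic step on a chelated ester dianion. Commercial ethyl (3R)-4-chloro-3-hydroxybutanoate F1 is coupled with isopropenylmagnesium bromide (CuI cat., THF, via the epoxide formed in situ) to give ethyl (3S)-3-hydroxy-5-methylhex-5-enoate F2. Transesterification with 8 (Ti(OiPr)4 cat., toluene, removal of ethanol) gives (2E)-3-methylhexa-2,5-dien-1-yl (3S)-3-hydroxy-5-methylhex-5-enoate F3. LDA (2.2 equiv, THF, −78 °C to rt) effects an Ireland–Claisen rearrangement of the lithium-chelated dianion, with attack anti to C7 on the chelate ring as in Fráter–Seebach alkylations, to give (2S,3S)-3-ethenyl-2-[(1S)-1-hydroxy-3-methylbut-3-en-1-yl]-3-methylhex-5-enoic acid F4. Esterification (Me3SiCHN2, MeOH/toluene) gives methyl (2S,3S)-3-ethenyl-2-[(1S)-1-hydroxy-3-methylbut-3-en-1-yl]-3-methylhex-5-enoate F5. Silylation (TBSOTf, 2,6-lutidine) gives methyl (2S,3S)-2-[(1S)-1-{[tert-butyl(dimethyl)silyl]oxy}-3-methylbut-3-en-1-yl]-3-ethenyl-3-methylhex-5-enoate F6. DIBAL-H (CH2Cl2, −78 °C) then gives 10, which is cyclised to 11 at room temperature with [Rh(dppe)]ClO4 (cat.) in CH2Cl2, where double bond migration is slow.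

Step 8. The branched reagent may enolise the hindered ketone or transfer hydride to it instead of adding, or the facial selectivity may erode. The fallback sets out from 11 and comes back at 13. Ring-closing metathesis is done first (second-generation Grubbs catalyst, CH2Cl2, 40 °C) to give the bicyclic ketone (3aS,4S,8aR)-4-{[tert-butyl(dimethyl)silyl]oxy}-6,8a-dimethyl-1,3a,4,5,8,8a-hexahydroazulen-3(2H)-one F7. The smaller, hydride-free isopropenylmagnesium bromide/CeCl3 (THF, −78 °C) should add from the face opposite the angular methyl and the C5–C6 bond to give (3S,3aS,4S,8aR)-4-{[tert-butyl(dimethyl)silyl]oxy}-6,8a-dimethyl-3-(prop-1-en-2-yl)-1,2,3,3a,4,5,8,8a-octahydroazulen-3-ol F8. Chemoselective hydrogenation of the 1,1-disubstituted alkene (H2, RhCl(PPh3)3, benzene) leaves the trisubstituted ring alkene and gives 13.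

Step 11. Oxygen delivery from the homoallylic hydroxyl may be slow or poorly face-selective in the flexible seven-membered ring. The fallback sets out from 14 and comes back at 16. Benzoylation first (Bz2O, Et3N, DMAP, CH2Cl2) gives (3R,3aS,4S,8aR)-3-hydroxy-6,8a-dimethyl-3-(propan-2-yl)-1,2,3,3a,4,5,8,8a-octahydroazulen-4-yl benzoate F9. Epoxidation with mCPBA (NaHCO3, CH2Cl2, 0 °C) under steric control, anti to the angular methyl on C1, should then give 16 directly.

**Further compounds**

F1 | step 7 | ethyl (3R)-4-chloro-3-hydroxybutanoate (commercial starting material of the fallback) | CCOC(=O)C[C@@H](O)CCl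
F2 | step 7 | ethyl (3S)-3-hydroxy-5-methylhex-5-enoate | CCOC(=O)C[C@@H](O)CC(C)=C
F3 | step 7 | (2E)-3-methylhexa-2,5-dien-1-yl (3S)-3-hydroxy-5-methylhex-5-enoate | C=CC/C(C)=C/COC(=O)C[C@@H](O)CC(C)=C
F4 | step 7 | (2S,3S)-3-ethenyl-2-[(1S)-1-hydroxy-3-methylbut-3-en-1-yl]-3-methylhex-5-enoic acid | OC(=O)[C@@H]([C@@](C)(CC=C)C=C)[C@@H](O)CC(C)=C
F5 | step 7 | methyl (2S,3S)-3-ethenyl-2-[(1S)-1-hydroxy-3-methylbut-3-en-1-yl]-3-methylhex-5-enoate | COC(=O)[C@@H]([C@@](C)(CC=C)C=C)[C@@H](O)CC(C)=C
F6 | step 7 | methyl (2S,3S)-2-[(1S)-1-{[tert-butyl(dimethyl)silyl]oxy}-3-methylbut-3-en-1-yl]-3-ethenyl-3-methylhex-5-enoate | COC(=O)[C@@H]([C@@](C)(CC=C)C=C)[C@@H](O[Si](C)(C)C(C)(C)C)CC(C)=C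
F7 | step 8 | (3aS,4S,8aR)-4-{[tert-butyl(dimethyl)silyl]oxy}-6,8a-dimethyl-1,3a,4,5,8,8a-hexahydroazulen-3(2H)-one | O=C1CC[C@]2(C)CC=C(C)C[C@H](O[Si](C)(C)C(C)(C)C)[C@H]21
F8 | step 8 | (3S,3aS,4S,8aR)-4-{[tert-butyl(dimethyl)silyl]oxy}-6,8a-dimethyl-3-(prop-1-en-2-yl)-1,2,3,3a,4,5,8,8a-octahydroazulen-3-ol | C=C(C)[C@]1(O)CC[C@]2(C)CC=C(C)C[C@H](O[Si](C)(C)C(C)(C)C)[C@H]21
F9 | step 11 | (3R,3aS,4S,8aR)-3-hydroxy-6,8a-dimethyl-3-(propan-2-yl)-1,2,3,3a,4,5,8,8a-octahydroazulen-4-yl benzoate | CC(C)[C@]1(O)CC[C@]2(C)CC=C(C)C[C@H](OC(=O)c3ccccc3)[C@H]21
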